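The readings come from a simulation on assumed constants; the scatter is artificial.

In a one-step world the single-handed coupling partner picks one hand of the racemate, the left-handed product piles up, and its excess stays where the choice put it. The earlier runs behave otherwise, so when I repeat this flask I watch the difference between the products and not their total.

common to all: left-handed substrate 0.10 M; right-handed substrate 0.10 M
- alpha: coupling partner 1.2 equiv; run made earlier
- delta: coupling partner 1.7 equiv; run made earlier
- beta: coupling partner 3.4 equiv; run made earlier
- oak: coupling partner 1.00 equiv; time 2.5 d
- ash: coupling partner 1.50 equiv; time 2.5 d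
- alder: coupling partner 2.00 equiv; time 2.5 d
- cedar: coupling partner 3.00 equiv; time 2.5 d

- alpha (time / d: left-handed product / %, right-handed product / %): 0.208: 5.0, 1.0; 0.625: 7.7, 4.1; 1.25: 10.2, 5.4; 1.67: 9.5, 6.6; 2.50: 9.3, 7.3
- delta (time / d: left-handed product / %, right-handed product / %): 0.208: 6.9, 0; 0.625: 12.2, 3.1; 1.25: 15.3, 5.8; 1.67: 13.7, 9.2; 2.50: 14.5, 10.2
- beta (time / d: left-handed product / %, right-handed product / %): 0.208: 12.7, 3.4; 0.417: 16.3, 4.6; 0.625: 21.0, 7.1; 1.25: 22.5, 15.3; 2.50: 18.4, 16.5

(each reading ± 1 percentage point)

- coupling partner is single-handed; left-handed substrate and right-handed substrate are mirror images of each other, charged as a racemate, each of them at the stated concentration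
- an excess is the difference of the two amounts in percent of their sum
- "hardly changes" means that all values lie within two and a half points (for a concentration: within two and a half percent of the largest)
- the handed part of coupling partner does not stay in what it makes, so the products of the two hands are mirror images too

- excess of left-handed product over right-handed product at the end for oak, ash, alder, cedar, in this order
- the course of these numbers from the first flask to the last (rises all the way / falls all the way / falls, then rises / rises, then falls / hardly changes)

The ladder starts with the coupling. Summed over alpha, delta and beta, the two products stand at 74 percentage points at 1.25 d and 76 points at 2.50 d, a rise within the scatter of the readings, so these sums do not show whether the making goes on or has stopped. Over the same interval the summed c(left-handed product) − c(right-handed product) falls from 22 points to 8.2 points. I read this next rung as racemisation, a first-order loss, and carry the half-life of that difference, read here as 0.899 d. It is shorter than the interval.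

A first-order clock contains no amount of partner, so I expect the loading to scale both products and leave their ratio. The end excesses of alpha, delta and beta, 12.0%, 17.4% and 5.44%, show no steady course with loading. The last rung is the end itself: the pooled excess of 28.9% at 1.25 d, run forward on this clock, gives me 11.0% at 2.5 d for oak, ash, alder and cedar alike.

The forecast gives 10%, 10%, 10% and 10%, a course that hardly changes, on the grounds of “first-order racemisation of the product”, and it stands below my figure.

The flasks give 11.6%, 11.3%, 11.0% and 10.5%, and the course hardly changes.

    coupling partner + left-handed substrate → left-handed product (k = 0.00400 L mol⁻¹ min⁻¹)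
    left-handed product ⇌ right-handed product (k = 4.30 × 10⁻⁴ min⁻¹)
    2 coupling partner → self-condensation product (k = 6.00 × 10⁻⁴ L mol⁻¹ min⁻¹)
    right-handed substrate ⇌ achiral form (K = 0.640, k = 6.00 × 10⁻⁴ min⁻¹)
    coupling partner + right-handed substrate → right-handed product (k = 2.50 × 10⁻⁴ L mol⁻¹ min⁻¹)
    coupling partner → decomposed reagent (k = 5.50 × 10⁻⁴ min⁻¹)
    left-handed substrate ⇌ achiral form (K = 0.640, k = 6.00 × 10⁻⁴ min⁻¹)

The exchange between the two products is the main reason for the low excess: with that step taken away, oak ends at 86.8% and not 11.6%. Now I apply the carried half-life to the simulated states. Oak stands at an excess of 33.8% at 1.25 d, and 0.899 d carries that to 12.9% at 2.50 d, where the flask shows 11.6%. Cedar stands at 30.7% at 1.25 d, and the same clock carries it to 11.7% at 2.50 d, where the flask shows 10.5%.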